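## Structural features

Atom numbers follow the butanedioic chain of the target and are kept for all intermediates: C1 is the free carboxyl carbon, C2 carries ring A (4-hydroxyphenyl) directly, C3 carries the CH2 that leads to ring B (3-hydroxy-4-prenylphenyl), and C4 is the methyl ester carbon. The molecule is an open-chain 2-aryl-3-benzylsuccinic acid whose two chemically similar carboxyls are differentiated as acid (C1) and methyl ester (C4). C2 and C3 are adjacent stereocentres, both R. If C1 and C4 are joined through oxygen in thought, ring A and the benzyl group lie cis on the five-membered ring, so the target belongs to the erythro (pseudo-meso) series, the less stable one in any cyclic derivative. C2–H is benzylic and α to a carbonyl and epimerises easily whenever C1 is an ester, anhydride or imide and a base is present; C3–H is an ordinary ester α-hydrogen. Fragile groups are the prenyl C=C ortho to a free phenol (acid closes it to a chroman; heterogeneous hydrogenation or ozone destroys it), the two phenols, and the acid/ester pair, which any equilibrating esterification would scramble. Ring B has prenyl ortho to OH and para to the side chain, a pattern that direct prenylation of a 3-alkylphenol does not give cleanly. The real difficulty is to create both contiguous stereocentres in the contra-thermodynamic cis relation with the right absolute sense, and then to put OH and OMe on the correct carboxyls without disturbing C2–H. The key step exploits the fact that O, C1, C2, C3 and C4 form a latent maleic anhydride ring: with C2=C3 inside that ring the alkene geometry is locked, and syn addition of H2 to C2 and C3 can only give the cis pair.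

## Logic of the disconnections

In one sentence: both stereocentres are made together by enantioface-selective syn-hydrogenation of the ring-locked tetrasubstituted C2=C3 bond of 10. This does not describe the routes usually drawn first (benzylation of a succinate enolate, or hydrogenation of the exocyclic benzylidene of a Stobbe half-ester), which set one centre at a time.

13 ⇒ 12. Bonds concerned: the two phenolic O–acetyl bonds. The phenols must be masked while C1/C4 form an anhydride and during hydrogenation. Acetate is the mask that step 4 installs at no extra cost, and it leaves under conditions where C1 is a carboxylate and C2–H is therefore safe. The gain is a last step that is only a mild transesterification. The demand is cleavage without touching the C4 methyl ester or C3–H.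

12 ⇒ 11. Bond cut: C4–OMe, with C1 and C4 reconnected through oxygen. The ring turns the acid/ester problem into a choice between the two carbonyls of a pseudo-meso ring, the kind of choice alkaloid-mediated alcoholysis is known to make. The two carboxyls become one functional group and the two stereocentres become a cis-disubstituted ring that one syn addition can deliver. The demand is that methanol attacks C4 and not C1, and that the amine does not remove C2–H.

11 ⇒ 10 (key). Bonds cut: C2–H and C3–H. Both stereocentres are erased at once. Because C2=C3 lies in the ring, 10 has no alkene isomers, and the cis relation in 11 is the necessary result of suprafacial addition. The precursor is flat and achiral. The demand is a catalyst that reduces a tetrasubstituted electron-poor C=C with face selection, leaves the prenyl C=C alone, and works without base.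

10 ⇒ 8 (through 9). Bonds cut: the C1–O–C4 link and the two O–acetyl bonds; the C=C is moved from C2=C3 to the exocyclic C3=CH position. One reagent acetylates and dehydrates 8, and the exo-to-endo shift is downhill (tetrasubstituted alkene conjugated with both carbonyls and ring A). The gain is that a tetrasubstituted alkene comes from a trisubstituted one whose geometry does not matter. The demand is reversible removal of C2–H of 9 by a weak base without acylation of the anion. The acid/ester pattern that the Stobbe step gives in 7 is knowingly surrendered here, because the ring that locks the alkene needs both carboxyls.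

8 ⇒ 3 + 6 (through 7). Bond cut: C3=CH. This is a Stobbe union of a succinate with an aryl aldehyde, giving two fragments of similar size, each one step from commercial material. The demand is productive enolisation at C3 and tolerance of two phenoxides.

3 ⇒ 1 + 2. Bond cut: C2–C(ring A). Conjugate arylation of a fumarate makes the arylsuccinate in one step with the phenol free. A racemate suffices because C2 later becomes sp2.

6 ⇒ 4 + 5. Bond cut: C(ring B)–CH2 of the prenyl group. The bromine of 4 marks the only position (ortho to OH, para to CHO) where prenyl may enter, which removes the regiochemical problem of phenol prenylation. The demand is coupling at the unsubstituted allyl terminus.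

## Other disconnections considered

Alternative 1: (first to come to mind) cut the C3–CH2 bond to ring B. The forward key step is benzylation of the C3 lithium enolate of the enantiopure mixed diester A1 with the benzylic bromide A2 to give A3.
- In A1 the most acidic hydrogen is C2–H (benzylic and α to an ester), so a C3 enolate cannot be formed without risking the C2 configuration.
- Open-chain succinate enolates are expected to take the electrophile anti to the C2 substituent, which leads to the threo isomer A3 (2R,3S), the wrong relative configuration.
- The two centres need two separate asymmetric operations, and A2 alone costs three steps from 6.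

Alternative 2: cut C3–H and the benzylic C–H of the exocyclic alkene. The forward key step is rhodium/chiral bisphosphine hydrogenation of the Stobbe half-ester 7 (an itaconate-type substrate that already has acid at C1 and ester at C4) to give A4.
- This is well-precedented for C3, but C2 of 7 is already sp3 and racemic, so A4 is a pair of C2 epimers.
- The mixture cannot be corrected afterwards: in A4, C2–H is α to a carboxylate and C3–H is the more acidic one, so base would scramble the wrong centre.
- The chosen plan uses the same cheap Stobbe C–C bond formation but moves the alkene to C2=C3, so both centres are sp2 before hydrogen is added.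

Alternative 3: cut the C2–C3 bond. The forward key step is oxidative heterocoupling (Fe(acac)3 or a copper carboxylate as oxidant) of the lithium enolates of the chiral N-acyloxazolidinone A5 and the ester A6 to give A7.
- It is convergent and differentiates the carboxyls by construction.
- However, the bond joins two prostereogenic carbons in an intermolecular radical-type coupling: the auxiliary can bias only C2, and nothing controls C3, so no element favours the erythro isomer.
- Homocoupling is expected to compete, and A6 and the auxiliary add steps.
- In the chosen plan the relative configuration is a geometric consequence of the ring, not a selectivity to be hoped for.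

Key step: step 5

Assumption: the sense of induction cannot be fixed on paper for this substrate, so the ligand antipode in step 5 and the alkaloid pseudoenantiomer in step 6 (quinine is written; quinidine otherwise) are each chosen by one trial so that (2R,3R) material with the ester at C4 results.

## Route

Step 1
Reactants: 1 (4-hydroxyphenyl)boronic acid; 2 dimethyl fumarate
Product: 3 dimethyl 2-(4-hydroxyphenyl)butanedioate (racemic)
Conditions: [Rh(cod)OH]2 (1.5 mol %), 1 (1.5 equiv), dioxane/H2O 10:1, 50 °C
Reagents that add atoms: none
Why: Rhodium-catalysed conjugate addition of an arylboronic acid (Hayashi–Miyaura reaction): transmetalation to aryl–rhodium, insertion of the fumarate C=C and protonolysis by water; the free phenol is tolerated and the racemic C2 centre is irrelevant because it becomes sp2 in step 4.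

Step 2
Reactants: 4 4-bromo-3-hydroxybenzaldehyde; 5 tributyl(3-methylbut-2-en-1-yl)stannane
Product: 6 3-hydroxy-4-(3-methylbut-2-en-1-yl)benzaldehyde
Conditions: Pd(PPh3)4 (5 mol %), DMF, 90 °C
Reagents that add atoms: none
Why: Stille coupling: zerovalent palladium inserts into the C–Br bond para to the formyl group, and reductive elimination at the unsubstituted allyl terminus (the other would build a quaternary carbon) should give the linear prenyl arene; the neutral conditions tolerate phenol and aldehyde, and the bromine fixes the ring B pattern.

Step 3
Reactants: 3 dimethyl 2-(4-hydroxyphenyl)butanedioate; 6 3-hydroxy-4-(3-methylbut-2-en-1-yl)benzaldehyde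
Product: 8 2-(4-hydroxyphenyl)-3-{(E)-[3-hydroxy-4-(3-methylbut-2-en-1-yl)phenyl]methylidene}butanedioic acid (racemic), via Stobbe half-ester 7 (not isolated)
Conditions: KOtBu (4.5 equiv), tBuOH/THF, 50 °C; then 2 M aq KOH, 70 °C; then 1 M HCl to pH 2, 0 °C
Reagents that add atoms: potassium hydroxide (aqueous), [K+].[OH-]
Why: Stobbe condensation: the C3 ester enolate adds to the aldehyde, the alkoxide lactonises onto the C1 ester and E1cB ring opening gives the benzylidene half-ester carboxylate 7, which hot aqueous KOH saponifies at C4. The phenoxide of 6 is meta to the formyl group and so not conjugated with it, and the para-phenoxide of 3 disfavours deprotonation at C2, so both should be spectators.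

Step 4
Reactants: 8 2-(4-hydroxyphenyl)-3-{(E)-[3-hydroxy-4-(3-methylbut-2-en-1-yl)phenyl]methylidene}butanedioic acid
Product: 10 4-[4-({3-acetoxy-4-(3-methylbut-2-en-1-yl)phenyl}methyl)-2,5-dioxo-2,5-dihydrofuran-3-yl]phenyl acetate, via benzylidenesuccinic anhydride diacetate 9 (not isolated)
Conditions: Ac2O (5 equiv), pyridine (6 equiv), CH2Cl2, 0 °C to rt; evaporate with toluene; then Et3N (0.2 equiv), toluene, 40 °C
Reagents that add atoms: acetic anhydride, CC(=O)OC(C)=O
Why: Acetic anhydride/pyridine acetylates both phenols and dehydrates the 1,4-diacid to the five-membered anhydride 9. Catalytic triethylamine then removes C2–H (benzylic, α-carbonyl, giving a 2-oxidofuran-type anion) and reprotonation at the exocyclic carbon moves the C=C into the ring, as in the itaconic-to-citraconic anhydride shift; 10 should be favoured because its alkene is tetrasubstituted and conjugated with both carbonyls and ring A.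

Step 5
Reactants: 10 4-[4-({3-acetoxy-4-(3-methylbut-2-en-1-yl)phenyl}methyl)-2,5-dioxo-2,5-dihydrofuran-3-yl]phenyl acetate
Product: 11 4-[(3R,4R)-4-({3-acetoxy-4-(3-methylbut-2-en-1-yl)phenyl}methyl)-2,5-dioxooxolan-3-yl]phenyl acetate
Conditions: H2 (50 bar), [Rh(cod)Cl]2 (1 mol %), chiral ligand N-[3,5-bis(trifluoromethyl)phenyl]-N'-{1-[1',2-bis(diphenylphosphino)ferrocenyl]ethyl}thiourea (2.2 mol %, single enantiomer), CH2Cl2, 30 °C
Reagents that add atoms: none
Why: Monovalent rhodium on the chiral bisphosphine adds H2 oxidatively, the C2=C3 bond of 10 coordinates while the thiourea N–H groups hold one anhydride carbonyl by hydrogen bonding, and migratory insertion followed by reductive elimination delivers both hydrogens to the same face. The closest known reaction types are the rhodium/bisphosphine–thiourea asymmetric hydrogenation of substituted maleic anhydrides and maleimides and the asymmetric hydrogenation of tetrasubstituted α-aryl acrylic acid derivatives. No ring is closed; the existing anhydride ring holds the two carbonyls cis and so fixes the alkene geometry that an open-chain diester could lose. C2 and C3 are therefore set together: the relative configuration (ring A and benzyl cis) follows from syn addition to the ring-locked alkene, and the absolute configuration (R at both) from the face exposed by the ligand. Enantioface selection is to come from two-point binding (alkene to rhodium, carbonyl to thiourea) of a nearly planar substrate. Chemoselection against the prenyl C=C rests on that alkene being trisubstituted, unactivated and without a hydrogen-bond acceptor to bring it to the metal. The cis relation is preserved because no base is present, although C2–H of 11 is acidic; the aryl acetates and the anhydride are inert in aprotic CH2Cl2.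

Step 6
Reactants: 11 4-[(3R,4R)-4-({3-acetoxy-4-(3-methylbut-2-en-1-yl)phenyl}methyl)-2,5-dioxooxolan-3-yl]phenyl acetate
Product: 12 (2R,3R)-2-(4-acetoxyphenyl)-3-{[3-acetoxy-4-(3-methylbut-2-en-1-yl)phenyl]methyl}-4-methoxy-4-oxobutanoic acid
Conditions: MeOH (3 equiv), quinine (1.1 equiv), toluene, −50 °C; then cold 1 M HCl wash
Reagents that add atoms: methanol, CO
Why: Cinchona-alkaloid-mediated methanolysis of a cyclic anhydride, the reaction type used to desymmetrise meso anhydrides and to resolve 2-arylsuccinic anhydrides regiodivergently. 11 is pseudo-meso, so its two carbonyls sit in nearly mirror-image surroundings and the matched alkaloid should deliver methanol to C4; the weak amine base at low temperature should leave C2–H untouched, and no stereocentre is formed or broken.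

Step 7
Reactants: 12 (2R,3R)-2-(4-acetoxyphenyl)-3-{[3-acetoxy-4-(3-methylbut-2-en-1-yl)phenyl]methyl}-4-methoxy-4-oxobutanoic acid
Product: 13 (2R,3R)-3-{[3-hydroxy-4-(3-methylbut-2-en-1-yl)phenyl]methyl}-2-(4-hydroxyphenyl)-4-methoxy-4-oxobutanoic acid
Conditions: K2CO3 (3 equiv), MeOH, 0 °C; then 1 M HCl to pH 3, 0 °C
Reagents that add atoms: none
Why: Zemplén-type transesterification of the two phenyl acetates to methyl acetate. C1 is a carboxylate under these conditions, so C2–H is not acidic; carbonate at 0 °C should not remove C3–H; and exchange at the C4 methyl ester in methanol is degenerate.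

## Compound list

1 | (4-hydroxyphenyl)boronic acid | OB(O)c1ccc(O)cc1 | starting material
2 | dimethyl fumarate | COC(=O)/C=C/C(=O)OC | starting material
3 | dimethyl 2-(4-hydroxyphenyl)butanedioate (racemic) | COC(=O)CC(C(=O)OC)c1ccc(O)cc1 | intermediate
4 | 4-bromo-3-hydroxybenzaldehyde | O=Cc1ccc(Br)c(O)c1 | starting material
5 | tributyl(3-methylbut-2-en-1-yl)stannane | CCCC[Sn](CCCC)(CCCC)CC=C(C)C | starting material
6 | 3-hydroxy-4-(3-methylbut-2-en-1-yl)benzaldehyde | O=Cc1ccc(CC=C(C)C)c(O)c1 | intermediate
7 | (3E)-4-[3-hydroxy-4-(3-methylbut-2-en-1-yl)phenyl]-2-(4-hydroxyphenyl)-3-(methoxycarbonyl)but-3-enoic acid (racemic; potassium salt in the flask) | COC(=O)/C(=C/c1ccc(CC=C(C)C)c(O)c1)C(C(=O)O)c1ccc(O)cc1 | intermediate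
8 | 2-(4-hydroxyphenyl)-3-{(E)-[3-hydroxy-4-(3-methylbut-2-en-1-yl)phenyl]methylidene}butanedioic acid (racemic) | OC(=O)/C(=C/c1ccc(CC=C(C)C)c(O)c1)C(C(=O)O)c1ccc(O)cc1 | intermediate
9 | 4-[(4E)-4-({3-acetoxy-4-(3-methylbut-2-en-1-yl)phenyl}methylidene)-2,5-dioxooxolan-3-yl]phenyl acetate (racemic) | CC(=O)Oc1ccc(cc1)C2C(=O)OC(=O)/C2=C/c3ccc(CC=C(C)C)c(OC(C)=O)c3 | intermediate
10 | 4-[4-({3-acetoxy-4-(3-methylbut-2-en-1-yl)phenyl}methyl)-2,5-dioxo-2,5-dihydrofuran-3-yl]phenyl acetate | CC(=O)Oc1ccc(cc1)C2=C(Cc3ccc(CC=C(C)C)c(OC(C)=O)c3)C(=O)OC2=O | intermediate
11 | 4-[(3R,4R)-4-({3-acetoxy-4-(3-methylbut-2-en-1-yl)phenyl}methyl)-2,5-dioxooxolan-3-yl]phenyl acetate | CC(=O)Oc1ccc(cc1)[C@@H]2C(=O)OC(=O)[C@@H]2Cc3ccc(CC=C(C)C)c(OC(C)=O)c3 | intermediate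
12 | (2R,3R)-2-(4-acetoxyphenyl)-3-{[3-acetoxy-4-(3-methylbut-2-en-1-yl)phenyl]methyl}-4-methoxy-4-oxobutanoic acid | COC(=O)[C@H](Cc1ccc(CC=C(C)C)c(OC(C)=O)c1)[C@@H](C(=O)O)c1ccc(OC(C)=O)cc1 | intermediate
13 | (2R,3R)-3-{[3-hydroxy-4-(3-methylbut-2-en-1-yl)phenyl]methyl}-2-(4-hydroxyphenyl)-4-methoxy-4-oxobutanoic acid | COC(=O)[C@H](Cc1ccc(CC=C(C)C)c(O)c1)[C@@H](C(=O)O)c1ccc(O)cc1 | target

## Step count and least certain steps

Total: 7 steps. Longest linear sequence: 6 steps (1, 3, 4, 5, 6, 7); step 2 supplies the second fragment in one step.

**Step 5 (key).** The tetrasubstituted alkene, with ring A twisted out of plane, may take up hydrogen slowly, and the two-point binding that gives face selection with trisubstituted maleic anhydrides may discriminate less well here. Slow migration of the prenyl double bond by a rhodium hydride is a further possibility. The fallback changes both substrate and directing principle to a carboxylate-directed ruthenium hydrogenation. It sets out from 10. Aqueous NaOH in MeOH, then adjustment to about pH 8, opens the ring and removes the acetates to give disodium (2Z)-2-(4-hydroxyphenyl)-3-{[3-hydroxy-4-(3-methylbut-2-en-1-yl)phenyl]methyl}but-2-enedioate F1. Hydrogenation with Ru(OAc)2[(S)-BINAP] or its antipode (H2 60–100 bar, MeOH), in which the substrate carboxylate binds ruthenium and an isolated trisubstituted alkene is not expected to react, followed by acidification, should give (2R,3R)-2-(4-hydroxyphenyl)-3-{[3-hydroxy-4-(3-methylbut-2-en-1-yl)phenyl]methyl}butanedioic acid F2. Ac2O/pyridine in CH2Cl2 at 0 °C re-acetylates and closes the ring, rejoining the route at 11.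

**Step 6.** Methanol may attack the C1 carbonyl as well, because the inherent steric and electronic bias between an α-aryl and an α-benzyl carbonyl is small and the outcome rests on catalyst control. The amine might also epimerise C2 to the trans anhydride before ring opening. The fallback differentiates by hydrolysis of a diester instead of alcoholysis of the ring, and sets out from 11. Uncatalysed methanolysis (MeOH, 40 °C) gives 12 together with the regioisomeric half-ester (2R,3R)-3-(4-acetoxyphenyl)-2-{[3-acetoxy-4-(3-methylbut-2-en-1-yl)phenyl]methyl}-4-methoxy-4-oxobutanoic acid F3. Trimethylsilyldiazomethane in MeOH/toluene converts both to the single diester dimethyl (2R,3R)-2-(4-acetoxyphenyl)-3-{[3-acetoxy-4-(3-methylbut-2-en-1-yl)phenyl]methyl}butanedioate F4. A hydrolase (pig liver esterase as first candidate, pH 7 buffer with acetone) is then asked to cleave the two phenyl acetates and, of the two methyl esters, the electronically activated α-aryl one at C1, under conditions too mild for epimerisation. The regiochemical preference of the enzyme is unknown and would need screening. This rejoins the route at 13.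

**Step 3.** With two phenoxides present, the polyanions may be poorly soluble and the aldehyde less electrophilic, so the aldol step may be slow and retro-aldol or unproductive enolate chemistry may take over. The fallback forms the same C3=CH bond under neutral conditions by a phosphine-mediated Wittig-type olefination. It sets out from 1 and 6. Rhodium-catalysed hydroarylation of dimethyl acetylenedicarboxylate with 1 ([Rh(cod)OH]2, dioxane/H2O) gives dimethyl (2Z)-2-(4-hydroxyphenyl)but-2-enedioate F5. Tributylphosphine adds at C3, proton transfer gives the C3 ylide, and reaction with 6 gives dimethyl 2-(4-hydroxyphenyl)-3-{(E)-[3-hydroxy-4-(3-methylbut-2-en-1-yl)phenyl]methylidene}butanedioate F6. Aqueous KOH then acid gives 8, where the route is rejoined.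

**Step 4.** With acetic anhydride present while the enolisable anhydride 9 meets base, O-acetylation of the 2-oxidofuran anion may compete, and the exo-to-endo shift may stop short of completion. The fallback separates acylation from ring closure and sets out from 8. Schotten–Baumann acetylation (Ac2O, aq NaOH, 0 °C, then acidification) gives 2-(4-acetoxyphenyl)-3-{(E)-[3-acetoxy-4-(3-methylbut-2-en-1-yl)phenyl]methylidene}butanedioic acid F7. Dicyclohexylcarbodiimide in CH2Cl2 closes this to 9 with no acyl donor present, and catalytic Et3N then effects the double-bond shift, rejoining the route at 10.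

**Step 2.** Allylic transposition during transmetalation or reductive elimination would put the 1,1-dimethylallyl group on ring B instead of the linear prenyl group. The fallback avoids an unsymmetrical allyl metal and sets out from 4. Stille coupling with allyltributylstannane (Pd(PPh3)4, DMF) gives 3-hydroxy-4-(prop-2-en-1-yl)benzaldehyde F8, and cross-metathesis with excess 2-methylbut-2-ene (second-generation Grubbs catalyst, CH2Cl2, 40 °C) turns the allyl into the prenyl group, rejoining the route at 6.

## Further compounds

F1 | step 5 | disodium (2Z)-2-(4-hydroxyphenyl)-3-{[3-hydroxy-4-(3-methylbut-2-en-1-yl)phenyl]methyl}but-2-enedioate | [Na+].[Na+].[O-]C(=O)/C(=C(/Cc1ccc(CC=C(C)C)c(O)c1)C([O-])=O)c1ccc(O)cc1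
F2 | step 5 | (2R,3R)-2-(4-hydroxyphenyl)-3-{[3-hydroxy-4-(3-methylbut-2-en-1-yl)phenyl]methyl}butanedioic acid | OC(=O)[C@H](Cc1ccc(CC=C(C)C)c(O)c1)[C@@H](C(=O)O)c1ccc(O)cc1
F3 | step 6 | (2R,3R)-3-(4-acetoxyphenyl)-2-{[3-acetoxy-4-(3-methylbut-2-en-1-yl)phenyl]methyl}-4-methoxy-4-oxobutanoic acid | OC(=O)[C@H](Cc1ccc(CC=C(C)C)c(OC(C)=O)c1)[C@@H](C(=O)OC)c1ccc(OC(C)=O)cc1
F4 | step 6 | dimethyl (2R,3R)-2-(4-acetoxyphenyl)-3-{[3-acetoxy-4-(3-methylbut-2-en-1-yl)phenyl]methyl}butanedioate | COC(=O)[C@H](Cc1ccc(CC=C(C)C)c(OC(C)=O)c1)[C@@H](C(=O)OC)c1ccc(OC(C)=O)cc1
F5 | step 3 | dimethyl (2Z)-2-(4-hydroxyphenyl)but-2-enedioate | COC(=O)/C=C(\C(=O)OC)c1ccc(O)cc1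
F6 | step 3 | dimethyl 2-(4-hydroxyphenyl)-3-{(E)-[3-hydroxy-4-(3-methylbut-2-en-1-yl)phenyl]methylidene}butanedioate | COC(=O)/C(=C/c1ccc(CC=C(C)C)c(O)c1)C(C(=O)OC)c1ccc(O)cc1
F7 | step 4 | 2-(4-acetoxyphenyl)-3-{(E)-[3-acetoxy-4-(3-methylbut-2-en-1-yl)phenyl]methylidene}butanedioic acid | CC(=O)Oc1ccc(cc1)C(C(=O)O)/C(=C\c1ccc(CC=C(C)C)c(OC(C)=O)c1)C(=O)O
F8 | step 2 | 3-hydroxy-4-(prop-2-en-1-yl)benzaldehyde | O=Cc1ccc(CC=C)c(O)c1
A1 | alternative 1 | 1-tert-butyl 4-methyl (2R)-2-{4-[(tert-butyldimethylsilyl)oxy]phenyl}butanedioate | COC(=O)C[C@@H](C(=O)OC(C)(C)C)c1ccc(O[Si](C)(C)C(C)(C)C)cc1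
A2 | alternative 1 | 4-(bromomethyl)-2-[(tert-butyldimethylsilyl)oxy]-1-(3-methylbut-2-en-1-yl)benzene | BrCc1ccc(CC=C(C)C)c(O[Si](C)(C)C(C)(C)C)c1
A3 | alternative 1 | 1-tert-butyl 4-methyl (2R,3S)-2-{4-[(tert-butyldimethylsilyl)oxy]phenyl}-3-({3-[(tert-butyldimethylsilyl)oxy]-4-(3-methylbut-2-en-1-yl)phenyl}methyl)butanedioate | COC(=O)[C@@H](Cc1ccc(CC=C(C)C)c(O[Si](C)(C)C(C)(C)C)c1)[C@@H](C(=O)OC(C)(C)C)c1ccc(O[Si](C)(C)C(C)(C)C)cc1
A4 | alternative 2 | (3R)-3-{[3-hydroxy-4-(3-methylbut-2-en-1-yl)phenyl]methyl}-2-(4-hydroxyphenyl)-4-methoxy-4-oxobutanoic acid (mixture of C2 epimers) | COC(=O)[C@H](Cc1ccc(CC=C(C)C)c(O)c1)C(C(=O)O)c1ccc(O)cc1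
A5 | alternative 3 | (4R)-4-benzyl-3-(2-{4-[(tert-butyldimethylsilyl)oxy]phenyl}acetyl)-1,3-oxazolidin-2-one | O=C1OC[C@@H](Cc2ccccc2)N1C(=O)Cc1ccc(O[Si](C)(C)C(C)(C)C)cc1
A6 | alternative 3 | methyl 3-{3-[(tert-butyldimethylsilyl)oxy]-4-(3-methylbut-2-en-1-yl)phenyl}propanoate | COC(=O)CCc1ccc(CC=C(C)C)c(O[Si](C)(C)C(C)(C)C)c1
A7 | alternative 3 | methyl (2R,3R)-4-[(4R)-4-benzyl-2-oxo-1,3-oxazolidin-3-yl]-3-{4-[(tert-butyldimethylsilyl)oxy]phenyl}-2-({3-[(tert-butyldimethylsilyl)oxy]-4-(3-methylbut-2-en-1-yl)phenyl}methyl)-4-oxobutanoate | COC(=O)[C@H](Cc1ccc(CC=C(C)C)c(O[Si](C)(C)C(C)(C)C)c1)[C@@H](C(=O)N1[C@H](Cc2ccccc2)COC1=O)c1ccc(O[Si](C)(C)C(C)(C)C)cc1
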